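You hold no rate constant for this flask, so work from the last readings of the two earlier runs.

| setting | south | west | flask |
|---|---|---|---|
| starting material | 0.14 M | 0.22 M | 0.10 M |
| partner | 0.11 M | 0.11 M | 0.110 M |
| remark | run made earlier | run made earlier |  |
| time |  |  | 6.0 min |

| run | time / min | starting material / % | first product / % |
|---|---|---|---|
| south | 1.00 | 51.0 | 34.4 |
| south | 2.00 | 43.6 | 37.1 |
| south | 3.00 | 42.1 | 37.3 |
| south | 4.00 | 41.7 | 37.7 |
| south | 5.00 | 41.9 | 38.0 |
| south | 6.00 | 41.0 | 37.7 |
| south | 8.00 | 41.3 | 37.1 |
| west | 0.500 | 68.9 | 26.0 |
| west | 0.833 | 62.8 | 29.2 |
| west | 1.33 | 60.3 | 30.7 |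
| west | 2.00 | 58.7 | 30.7 |
| west | 3.00 | 58.8 | 31.6 |
| west | 5.00 | 59.1 | 31.1 |
| west | 8.00 | 58.8 | 30.8 |

(readings scatter by 0.3 percentage points)



* the starting material standing at 6.0 min, as a percentage of the starting material charged
* the first product standing at 6.0 min, as a percentage of the starting material charged
* the other mono adduct standing at 6.0 min, as a percentage of the starting material charged
* the bis adduct standing at 6.0 min, as a percentage of the starting material charged

Turn the time first: the south run's starting material reads 42.1% at 3.00 min and 41.3% at 8.00 min, so I take this flask as finished by 6.0 min.

Turn the ratio of the charges next. By hand, a partner sits once in a mono adduct and twice in the bis adduct, so with the partner used up, in shares of starting material charged: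

twice starting material + first product + other mono adduct = 2 − partner charged / starting material charged

Without the other mono adduct, the two runs fall short by 1.7 percentage points on average, which I book as other mono adduct.

Turn the amounts last: the split needs a selectivity factor, and I use the competition number, first product / (A ln(1/A)) with A the starting material share, which equals one if first product takes partner as fast as starting material does. The two runs average 1.00.

Now iterate, starting with the partner entirely in bis adduct:

start: A = 45.0%, first product 36.0%
round one: A = 27.0%, first product 35.4%
round two: A = 27.3%, first product 35.5%

That leaves 35.5% bis adduct.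

The forecast, reckoned otherwise, says 25.5%, 39.7%, 1.7% and 33.1%, lower on starting material and higher on first product than mine, and its grounds open with: “Both runs level off”.

The flask gives 26.2%, 37.2%, 1.10% and 35.5%, and the forecast holds.

    starting material + partner → first product (k = 0.280 L mol⁻¹ s⁻¹)
    starting material + partner → other mono adduct (k = 0.0100 L mol⁻¹ s⁻¹)
    partner + first product → bis adduct (k = 0.250 L mol⁻¹ s⁻¹)
    partner + other mono adduct → bis adduct (k = 0.330 L mol⁻¹ s⁻¹)
    partner ⇌ dormant form (K = 0.390, k = 0.350 s⁻¹)

In this flask first product is made 2.44 times as fast as it is used up at 0.426 min, but at 6.00 min partner enters it at 0.79 of the rate at which partner enters bis adduct. By then 0.45% of the partner stands against 26% of the starting material, with 1.97 × 10⁻⁴ M of dormant form, which barely moves the bis adduct. This flask's own end gives a competition number of 1.06 against the runs' 1.00. With 1.00 and 0.066 M of partner, two rounds from 35.5% first product give 49.5% starting material, and that neighbour stands at 48.7%.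

The runs were generated by integration from invented constants; noise was put on by code.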